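- Target is what I follow through the blue and green runs, where third substrate stands at 0.12 M and 0.15 M and the other charges are alike.

the same everywhere: starting material 0.51 M; reagent 0.484 M

|  | second substrate | third substrate | remark | time |
|---|---|---|---|---|
| blue | 0.51 M | 0.12 M | run made earlier |  |
| green | 0.51 M | 0.15 M | run made earlier |  |
| north-east | 0.510 M | 0.100 M |  | 3.0 min |
| west | 0.510 M | 0.200 M |  | 3.0 min |

| run | time / s | target / % | side product / % | starting material / % |
|---|---|---|---|---|
| blue | 15.0 | 2.8 | 0.6 | 98.2 |
| blue | 40.0 | 4.8 | 2.4 | 93.5 |
| blue | 80.0 | 6.1 | 5.6 | 87.2 |
| blue | 120 | 7.2 | 10.1 | 80.6 |
| green | 15.0 | 1.9 | 0.3 | 98.1 |
| green | 40.0 | 4.1 | 2.2 | 94.2 |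
| green | 80.0 | 6.6 | 6.5 | 87.1 |
| green | 120 | 7.8 | 10.7 | 80.8 |

(each reading ± 0.5 percentage points)

- percent here means starting material units held: one side product counts as two
- a reading or a percentage of target counts all its forms, free or not

- which of these there is most of at the end, counted by the starting material in it, north-east (target / starting material / side product)
- which of these there is most of at the end, counted by the starting material in it, west (target / starting material / side product)
- the largest of these amounts at the end, in percent of the starting material charged, north-east
- the largest of these amounts at the end, in percent of the starting material charged, west

- At 120 s blue and green stand 0.2 percentage points apart in starting material, inside the scatter of 0.5 points, so I use their means and make one estimate for north-east and west, although both lie outside the third substrate range of the runs.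
- The fast rung is target: at its pace over the first 15.0 s, it would reach its level at 120 s in 47.9 s.
- The slow rung is starting material: at its late pace, what remains at 120 s would last 491 s, about ten times longer, so I treat target as a steady state that starting material slowly moves through.
- I take it that reagent makes target from starting material and that starting material then turns target into side product. Both steps scale with starting material, so the level should follow reagent.
- From the mean target reading of blue and green at 120 s, with its scatter, I read the held share, target held per reagent charged, both in molar: 0.0790.
- For north-east and west alike, my estimate at 3.0 min is that the held share gives 7.50% target. The late pace takes off another 9.9 points, which leaves 70.8% starting material and 21.7% for side product, so I expect starting material to lead.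
- The forecast, which differs slightly from my single figure, names starting material at 72% (69% to 81%) for north-east and starting material at 71% (68% to 74%) for west, “clearly the largest amount in both cases”.
- North-east gives starting material at 71.7%, and west gives starting material at 73.9%.

    starting material + reagent → target (k = 0.00302 M⁻¹ s⁻¹)
    second substrate + reagent → second product (k = 0.00109 M⁻¹ s⁻¹)
    third substrate + target ⇌ idle adduct, settled at all times (K = 4.09 M⁻¹)
    third substrate + reagent → third product (k = 0.00996 M⁻¹ s⁻¹)
    starting material + target → side product (k = 0.0281 M⁻¹ s⁻¹)

- The held share gave 7.50% target, and north-east holds 7.89% and west 8.27%, idle adduct counted. The neighbour is west with 1.2 M of reagent, and there the same share of 0.0790 gives 18.6% of the starting material charged. At 3.00 min that neighbour holds 18.6% target, idle adduct counted, with 45.1% starting material and 36.4% side product.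

Readings and results are calculated for an exercise; scatter was added.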